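The route rests on the aryl–CH disconnection. Removing the lactone oxygen (Baeyer–Villiger retron) turns the 6-oxabicyclo[3.2.2]nonene into a bicyclo[3.2.1]oct-3-ene-2,8-dione. In this dione the aryl-bearing CH (C7) of the two-carbon bridge is β to both ketones through the bridgehead CH (C1), so C1–C7 is an aldol-type bond. The key step exploits this. Its precursor is a 7-alkoxy analogue made by cationic [5+2] cycloaddition of a quinone monoketal with a chiral propenyl ether. Under BF3 it opens at C1–C7, the oxocarbenium carbon takes the 3,4,5-trimethoxyphenyl group from the boronic acid, and the benzylic cation left after loss of the auxiliary recloses on C1. One operation joins both halves and sets C1 and C7.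

Key step: step 7

Remark on numbering: 8 and 11 use bicyclo[3.2.1]octane numbering. C1 is the bridgehead CH, C2 the enone C=O, C3 carries allyl, C4 is =CH, C5 is the bridgehead C(OMe), C6 is CH(CH3), C7 is the CH that ends up aryl-bearing, and C8 is the bridging C=O.

Assumption: the (1R,2S)-auxiliary is taken to shield the alkene face whose blocking leads to the (5S,6R) series drawn for 8. If the sense of induction is the opposite, the equally available (1S,2R)-alcohol is used with no other change.

Step 1
Reactants: 1 3,4-dimethoxyphenol
Product: 2 4-(allyloxy)-1,2-dimethoxybenzene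
Conditions: allyl bromide, K2CO3, acetone, reflux
Reagents that add atoms: allyl bromide C=CCBr
Why: Williamson ether synthesis of an unhindered phenoxide with a primary allylic halide.

Step 2
Reactants: 2 4-(allyloxy)-1,2-dimethoxybenzene
Product: 3 2-allyl-4,5-dimethoxyphenol
Conditions: N,N-diethylaniline, 200 °C
Reagents that add atoms: none
Why: Aromatic Claisen rearrangement, in which the [3,3] shift should go to the free ortho carbon that is not flanked by a methoxy group.

Step 3
Reactants: 3 2-allyl-4,5-dimethoxyphenol
Product: 4 2-allyl-4,4,5-trimethoxycyclohexa-2,5-dien-1-one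
Conditions: PhI(OAc)2, MeOH, 0 °C
Reagents that add atoms: methanol CO
Why: Hypervalent-iodine oxidative dearomatisation, in which methanol adds to the methoxy-bearing para carbon, the best stabilised position of the phenoxenium ion, and gives the p-quinone monoketal.

Step 4
Reactants: 5 (1R,2S)-trans-2-phenylcyclohexan-1-ol
Product: 6 allyl (1R,2S)-2-phenylcyclohexyl ether
Conditions: NaH, allyl bromide, Bu4NI (cat.), THF, 0 °C to rt
Reagents that add atoms: allyl bromide C=CCBr
Why: Williamson ether synthesis at oxygen, which leaves both stereocentres of the auxiliary untouched.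

Step 5
Reactants: 6 allyl (1R,2S)-2-phenylcyclohexyl ether
Product: 7 (E)-prop-1-en-1-yl (1R,2S)-2-phenylcyclohexyl ether
Conditions: [Ir(cod)(PMePh2)2]PF6 (1 mol %, H2-activated), THF, rt
Reagents that add atoms: none
Why: Iridium-hydride-catalysed allyl-to-propenyl ether isomerisation (1,3-hydrogen shift), a reaction type that delivers the (E)-enol ether.

Step 6
Reactants: 4 2-allyl-4,4,5-trimethoxycyclohexa-2,5-dien-1-one; 7 (E)-prop-1-en-1-yl (1R,2S)-2-phenylcyclohexyl ether
Product: 8 (1R,5S,6R,7R)-3-allyl-5-methoxy-6-methyl-7-{[(1R,2S)-2-phenylcyclohexyl]oxy}bicyclo[3.2.1]oct-3-ene-2,8-dione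
Conditions: TMSOTf (20 mol %), CH2Cl2, −78 to −40 °C
Reagents that add atoms: none
Why: Cationic [5+2] cycloaddition of a p-quinone monoketal with an electron-rich alkene: TMSOTf ionises the ketal, the methyl-bearing nucleophilic carbon of the enol ether bonds to the methoxy-bearing para carbon (C5) and the oxocarbenium carbon is closed by the ring enol-ether carbon (C1), the suprafacial addition of the (E)-alkene with the bulky alkoxy group exo placing the methyl group endo (relative configuration of C1, C5, C6, C7), while the phenyl ring of the auxiliary shields one alkene face and so fixes the absolute configuration.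

Step 7
Reactants: 8 (1R,5S,6R,7R)-3-allyl-5-methoxy-6-methyl-7-{[(1R,2S)-2-phenylcyclohexyl]oxy}bicyclo[3.2.1]oct-3-ene-2,8-dione; 9 3,4,5-trimethoxyphenylboronic acid
Product: 11 (1R,5R,6R,7R)-3-allyl-5-methoxy-6-methyl-7-(3,4,5-trimethoxyphenyl)bicyclo[3.2.1]oct-3-ene-2,8-dione, via ring-opened benzylic ether 10 (not isolated)
Conditions: 9 (1.5 equiv), BF3·OEt2 (20 mol %), CH2Cl2/HFIP, −40 °C to rt
Reagents that add atoms: none
Why: Proposed new method: BF3 activates a ketone of 8 and the lone pair of the C7 alkoxy oxygen pushes open the C1–C7 bond (retro-Mukaiyama-aldol fragmentation), which unmasks a side-chain oxocarbenium ion at C7 and a vinylogous carboxylate (C8–O) that binds the boronic acid as an ate complex and lets the ipso carbon migrate to C7, giving 10; the closest known reaction types are the Petasis borono-Mannich reaction and the BF3-mediated arylation of acetals and N-acyliminium ions with organoboron reagents. The electron-rich benzylic ether 10 then ionises with loss of the auxiliary alcohol to the benzylic cation that is also the intermediate of stepwise cationic [5+2] cycloadditions of propenylarenes with quinone monoketals. Enol carbon C1, whose p orbital stands perpendicular to the dienone plane and points at the side chain held axially on C5, captures C7 and closes the five-membered ring C1–C7–C6–C5–C8 as a bridging C-alkylation of the 1,3-dicarbonyl unit (cation–enol closure, not a planar enolendo alkylation). C5 and C6 are not touched, C1 is dictated by the bridge to C5, and C7 places the aryl group exo, trans to the endo methyl group and away from the enone bridge. The step needs ipso instead of ortho attack of the arene, which the boron-to-carbon delivery inside the ate complex secures, and C- instead of O-capture of the cation, which is secured because O-capture (a hydrobenzofuranone) is reversible under the acid, so that material should funnel to the C-alkylated dione that such cations are known to give.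

Step 8
Reactants: 11 (1R,5R,6R,7R)-3-allyl-5-methoxy-6-methyl-7-(3,4,5-trimethoxyphenyl)bicyclo[3.2.1]oct-3-ene-2,8-dione
Product: 12 (1R,5S,8R,9R)-3-allyl-5-methoxy-9-methyl-8-(3,4,5-trimethoxyphenyl)-6-oxabicyclo[3.2.2]non-3-ene-2,7-dione (CNP0298078.1)
Conditions: mCPBA (1.1 equiv), CH2Cl2/aq. pH 7.5 phosphate buffer, 0 °C
Reagents that add atoms: mCPBA O=C(OO)c1cccc(Cl)c1
Why: Baeyer–Villiger oxidation, in which the strained non-conjugated bridging ketone C8 should add the peracid before the enone carbonyl, and the methoxy-bearing tertiary C5 (the best cation-stabilising neighbour) migrates with retention to become the acyl ketal carbon, while the electron-poor enone alkene is inert and the monosubstituted allyl alkene reacts more slowly.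

Compound list
1 | 3,4-dimethoxyphenol | COc1ccc(O)cc1OC | starting material
2 | 4-(allyloxy)-1,2-dimethoxybenzene | C=CCOc1ccc(OC)c(OC)c1 | intermediate
3 | 2-allyl-4,5-dimethoxyphenol | C=CCc1cc(OC)c(OC)cc1O | intermediate
4 | 2-allyl-4,4,5-trimethoxycyclohexa-2,5-dien-1-one | C=CCC1=CC(OC)(OC)C(OC)=CC1=O | intermediate
5 | (1R,2S)-trans-2-phenylcyclohexan-1-ol | O[C@@H]1CCCC[C@H]1c1ccccc1 | starting material
6 | allyl (1R,2S)-2-phenylcyclohexyl ether | C=CCO[C@@H]1CCCC[C@H]1c1ccccc1 | intermediate
7 | (E)-prop-1-en-1-yl (1R,2S)-2-phenylcyclohexyl ether | C/C=C/O[C@@H]1CCCC[C@H]1c1ccccc1 | intermediate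
8 | (1R,5S,6R,7R)-3-allyl-5-methoxy-6-methyl-7-{[(1R,2S)-2-phenylcyclohexyl]oxy}bicyclo[3.2.1]oct-3-ene-2,8-dione (6-endo-methyl, 7-exo-alkoxy) | C=CCC1=C[C@@]2(OC)C(=O)[C@@H](C1=O)[C@H](O[C@@H]3CCCC[C@H]3c3ccccc3)[C@H]2C | intermediate
9 | 3,4,5-trimethoxyphenylboronic acid | COc1cc(B(O)O)cc(OC)c1OC | starting material
10 | (4S)-2-allyl-5-hydroxy-4-methoxy-4-{(2R)-1-{[(1R,2S)-2-phenylcyclohexyl]oxy}-1-(3,4,5-trimethoxyphenyl)propan-2-yl}cyclohexa-2,5-dien-1-one (benzylic carbon epimeric, not isolated) | C=CCC1=C[C@](OC)([C@H](C)C(O[C@@H]2CCCC[C@H]2c2ccccc2)c2cc(OC)c(OC)c(OC)c2)C(O)=CC1=O | intermediate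
11 | (1R,5R,6R,7R)-3-allyl-5-methoxy-6-methyl-7-(3,4,5-trimethoxyphenyl)bicyclo[3.2.1]oct-3-ene-2,8-dione (6-endo-methyl, 7-exo-aryl) | C=CCC1=C[C@@]2(OC)C(=O)[C@@H](C1=O)[C@H](c1cc(OC)c(OC)c(OC)c1)[C@H]2C | intermediate
12 | (1R,5S,8R,9R)-3-allyl-5-methoxy-9-methyl-8-(3,4,5-trimethoxyphenyl)-6-oxabicyclo[3.2.2]non-3-ene-2,7-dione | C=CCC1=C[C@@]2(OC)OC(=O)[C@@H](C1=O)[C@H](c1cc(OC)c(OC)c(OC)c1)[C@H]2C | target

Total step count: 8.
Longest linear sequence: 6 (steps 1, 2, 3, 6, 7, 8).

Steps most likely to fail

1. Step 7 (Proposed new method).
- What may go wrong: the oxocarbenium ion may reclose faster than it is arylated while the boronic acid is consumed by protodeboronation. The arene may react through its activated ortho carbon. Reversible loss of the C6 proton from the cationic intermediates may erode the methyl stereocentre.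
- Fallback with known chemistry, from 8 back to 11: aqueous acid (TFA, THF/H2O) should drive the retro-aldol opening and hydrolyse the oxocarbenium ion to the aldehyde (2S)-2-[(1S)-5-allyl-2-hydroxy-1-methoxy-4-oxocyclohexa-2,5-dien-1-yl]propanal F1, which equilibrates with its lactol, and this frees the auxiliary. 3,4,5-Trimethoxyphenyltitanium triisopropoxide (from the aryl Grignard reagent and ClTi(OiPr)3, used in excess because of the acidic enol) should add only to the aldehyde. This gives the benzylic alcohol (4S)-2-allyl-5-hydroxy-4-[(2R)-1-hydroxy-1-(3,4,5-trimethoxyphenyl)propan-2-yl]-4-methoxycyclohexa-2,5-dien-1-one F2 as carbinol epimers. SnCl4 or TFA in CH2Cl2 at low temperature then ionises F2, and the acid-promoted benzylation of the 1,3-dicarbonyl unit closes the ring to 11.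

2. Step 6.
- What may go wrong: facial selectivity of the auxiliary may be low, the cation may be attacked at the allyl-bearing ring carbon, and the enol ether may oligomerise under the acid.
- Fallback, from 4 back to 12: chirality is introduced at the end instead. The cycloaddition of 4 with commercial ethyl prop-1-enyl ether should give racemic (1R*,5S*,6R*,7R*)-3-allyl-7-ethoxy-5-methoxy-6-methylbicyclo[3.2.1]oct-3-ene-2,8-dione F3. The conditions of step 7 convert it into the racemic 7-aryl dione F4. A Baeyer–Villiger monooxygenase (flavin- and NADPH-dependent, with cofactor recycling), screened for enantiomer discrimination, oxidises only the (1R,5R,6R,7R)-enantiomer in an enzymatic kinetic resolution that gives 12.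

3. Step 8.
- What may go wrong: epoxidation of the allyl group may compete with peracid addition to the hindered bridging ketone, and the acyl ketal may open under acid.
- Fallback, from 11 back to 12: a Baeyer–Villiger monooxygenase replaces the peracid. This enzyme class delivers oxygen through a flavin peroxide to ketones only and works at neutral pH. No new compound is made (F0).

Further compounds
F1 | step 7 | (2S)-2-[(1S)-5-allyl-2-hydroxy-1-methoxy-4-oxocyclohexa-2,5-dien-1-yl]propanal | C=CCC1=C[C@](OC)([C@H](C)C=O)C(O)=CC1=O
F2 | step 7 | (4S)-2-allyl-5-hydroxy-4-[(2R)-1-hydroxy-1-(3,4,5-trimethoxyphenyl)propan-2-yl]-4-methoxycyclohexa-2,5-dien-1-one (carbinol epimers) | C=CCC1=C[C@](OC)([C@H](C)C(O)c2cc(OC)c(OC)c(OC)c2)C(O)=CC1=O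
F3 | step 6 | racemic (1R*,5S*,6R*,7R*)-3-allyl-7-ethoxy-5-methoxy-6-methylbicyclo[3.2.1]oct-3-ene-2,8-dione (one enantiomer drawn) | C=CCC1=C[C@@]2(OC)C(=O)[C@@H](C1=O)[C@H](OCC)[C@H]2C
F4 | step 6 | racemic (1R*,5R*,6R*,7R*)-3-allyl-5-methoxy-6-methyl-7-(3,4,5-trimethoxyphenyl)bicyclo[3.2.1]oct-3-ene-2,8-dione (one enantiomer drawn) | C=CCC1=C[C@@]2(OC)C(=O)[C@@H](C1=O)[C@H](c1cc(OC)c(OC)c(OC)c1)[C@H]2C
F0 | step 8 | none | none
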